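**Retrosynthetic overview** (carbons numbered C1 = ester carbonyl to C20 = CHBr; the oxolane ring is O, C5, C6, C7, C8)
1. The last bond made is C10–C11. C10 is used with reversed polarity as the 1-bromoalkyne 8, and C11 as an (E)-alkenylborane made in the flask from terminal alkyne 12. Copper joins them, so two alkyne-level halves give the whole C20 chain in one operation.
2. Enabling feature: the conjugated enyne C9≡C10–C11=C12 on C8 of the oxolane ring. Its (E)-C11=C12 alkene is the syn-hydroboration image of a terminal C11≡C12 alkyne. The (Z)-bromoalkene C19=C20 is the reason the coupling metal is copper and not palladium.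
3. Bromoalkyne 8: C9≡C10 comes from the C9 aldehyde (Ohira–Bestmann, then bromination); C1–C2 come from cross-metathesis with methyl acrylate, followed by hydrogenation.
4. Ring formation: the oxolane, the only ring, is closed early (O–C8 bond) by cobalt-catalysed aerobic oxidative cyclisation of (S)-octa-1,7-dien-4-ol, which sets C8 trans to C5. The dienol comes from (S)-2-(but-3-en-1-yl)oxirane and vinylmagnesium bromide.
5. Bromodienyne 12: hept-6-yn-1-ol, oxidation, formyl Wittig (C17=C18, E), bromomethylene Wittig (C19=C20, Z).

Key step: step 11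

Remark on the chemistry: epoxide 1 and alkynol 9 are taken as commercial; C5 is bought with 1, and C8 is derived from it in step 2.

**Step 1**
Reactants: 1 (S)-2-(but-3-en-1-yl)oxirane
Product: 2 (S)-octa-1,7-dien-4-ol
Conditions: vinylMgBr (1.5 equiv), CuI (10 mol %), THF, –30 → 0 °C; then H2O
Reagents that add atoms: vinylmagnesium bromide, C=C[Mg]Br
Why: Copper-catalysed SN2 opening of a terminal epoxide by a Grignard reagent occurs at the unsubstituted carbon, so the C5 stereocentre of 1 is carried over untouched.

**Step 2**
Reactants: 2 (S)-octa-1,7-dien-4-ol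
Product: 3 [(2S,5S)-5-(prop-2-en-1-yl)oxolan-2-yl]methanol
Conditions: Co(modp)2 (10 mol %; modp = 1-morpholinocarbamoyl-4,4-dimethyl-1,3-pentanedionate, divalent cobalt), tBuOOH (10 mol %), O2 (1 atm), iPrOH, 55 °C
Reagents that add atoms: dioxygen, O=O
Why: Mukaiyama aerobic oxidative cyclisation of a pent-4-en-1-ol closes the ring 5-exo (C5–O onto C8) and traps the C9 radical with O2, and the new C8 centre should form trans to C5 under control of the existing carbinol centre (C5 substituent pseudo-equatorial in the transition state), while the allyl alkene cannot close a five-membered ring and should stay.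

**Step 3**
Reactants: 3 [(2S,5S)-5-(prop-2-en-1-yl)oxolan-2-yl]methanol
Product: 4 methyl (2E)-4-[(2S,5S)-5-(hydroxymethyl)oxolan-2-yl]but-2-enoate
Conditions: methyl acrylate (3 equiv), second-generation Hoveyda–Grubbs catalyst (3 mol %), CH2Cl2, 40 °C
Reagents that add atoms: methyl acrylate, C=CC(=O)OC
Why: Olefin cross-metathesis of a terminal alkene with an electron-poor acrylate should favour the cross product as the E enoate and tolerates the free alcohol; no stereocentre is involved.

**Step 4**
Reactants: 4 methyl (2E)-4-[(2S,5S)-5-(hydroxymethyl)oxolan-2-yl]but-2-enoate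
Product: 5 methyl 4-[(2R,5S)-5-(hydroxymethyl)oxolan-2-yl]butanoate
Conditions: H2 (1 atm), Pd/C (10 wt %), EtOAc, rt
Reagents that add atoms: none
Why: Heterogeneous catalytic hydrogenation saturates the conjugated alkene and leaves ester, ether and alcohol alone; the C5 descriptor changes from S to R only because the ligand priorities change.

**Step 5**
Reactants: 5 methyl 4-[(2R,5S)-5-(hydroxymethyl)oxolan-2-yl]butanoate
Product: 6 methyl 4-[(2R,5S)-5-formyloxolan-2-yl]butanoate
Conditions: TEMPO (10 mol %), PhI(OAc)2 (1.1 equiv), CH2Cl2, rt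
Reagents that add atoms: none
Why: TEMPO/PhI(OAc)2 oxidation stops at the aldehyde under non-basic conditions, so the alpha-oxygenated C8 centre should keep its configuration; the crude aldehyde is used at once.

**Step 6**
Reactants: 6 methyl 4-[(2R,5S)-5-formyloxolan-2-yl]butanoate
Product: 7 methyl 4-[(2R,5S)-5-ethynyloxolan-2-yl]butanoate
Conditions: dimethyl (1-diazo-2-oxopropyl)phosphonate (1.3 equiv), K2CO3 (2 equiv), MeOH, 0 °C → rt
Reagents that add atoms: dimethyl (1-diazo-2-oxopropyl)phosphonate, COP(=O)(OC)C(=[N+]=[N-])C(C)=O
Why: Seyferth–Gilbert homologation in the Ohira–Bestmann variant adds C10 and converts the aldehyde into the terminal alkyne under mild base in methanol, which is degenerate for the methyl ester and normally leaves alpha-alkoxy aldehydes configurationally intact.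

**Step 7**
Reactants: 7 methyl 4-[(2R,5S)-5-ethynyloxolan-2-yl]butanoate
Product: 8 methyl 4-[(2R,5S)-5-(bromoethynyl)oxolan-2-yl]butanoate
Conditions: NBS (1.1 equiv), AgNO3 (10 mol %), acetone, rt, dark
Reagents that add atoms: N-bromosuccinimide, O=C1CCC(=O)N1Br
Why: Silver-catalysed electrophilic bromination of a terminal alkyne via the silver acetylide gives the 1-bromoalkyne, the electrophilic form of C10, without any strong base.

**Step 8**
Reactants: 9 hept-6-yn-1-ol
Product: 10 hept-6-ynal
Conditions: TEMPO (10 mol %), PhI(OAc)2 (1.1 equiv), CH2Cl2, rt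
Reagents that add atoms: none
Why: TEMPO/PhI(OAc)2 oxidation of a primary alcohol to the aldehyde is inert toward the terminal alkyne.

**Step 9**
Reactants: 10 hept-6-ynal
Product: 11 (2E)-non-2-en-8-ynal
Conditions: Ph3P=CHCHO (1.1 equiv), toluene, 80 °C
Reagents that add atoms: (triphenylphosphoranylidene)acetaldehyde, O=CC=P(c1ccccc1)(c1ccccc1)c1ccccc1
Why: Wittig reaction with the stabilised formyl ylide should give the E enal (C17=C18) and add C18 and C19.

**Step 10**
Reactants: 11 (2E)-non-2-en-8-ynal
Product: 12 (1Z,3E)-1-bromodeca-1,3-dien-9-yne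
Conditions: Ph3PCH2Br Br (1.5 equiv), KOtBu (1.4 equiv), THF, –78 °C; then 11, –78 → 0 °C
Reagents that add atoms: (bromomethyl)triphenylphosphonium bromide, BrC[P+](c1ccccc1)(c1ccccc1)c1ccccc1.[Br-]
Why: Wittig bromomethylenation with the non-stabilised ylide Ph3P=CHBr at low temperature is kinetically controlled and should favour the Z bromoalkene (C19=C20), and keeping the base below the phosphonium salt avoids loss of HBr from the product.

**Step 11**
Reactants: 12 (1Z,3E)-1-bromodeca-1,3-dien-9-yne; 8 methyl 4-[(2R,5S)-5-(bromoethynyl)oxolan-2-yl]butanoate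
Product: 15 methyl 4-[(2R,5S)-5-[(3E,9E,11Z)-12-bromododeca-3,9,11-trien-1-yn-1-yl]oxolan-2-yl]butanoate, via (E)-alkenyldicyclohexylborane 13 (not isolated), via sodium alkenyl(methoxy)borate 14 (not isolated)
Conditions: Cy2BH (1.3 equiv; made in the flask from BH3·SMe2 and cyclohexene, THF, 0 °C), 12 (1.3 equiv), THF, 0 °C → rt; then NaOMe (1.3 equiv, 1 M in MeOH), Cu(acac)2 (5 mol %), 8 (1.0 equiv), –15 °C → rt
Reagents that add atoms: none
Why: Syn-hydroboration of the terminal alkyne of 12 by the bulky dialkylborane puts boron on C11 and fixes C11=C12 as E (13); methoxide turns 13 into borate 14, which hands the alkenyl group to copper with retention, and the alkenylcopper (monovalent copper, formed from Cu(acac)2 in the flask) attacks the electrophilic C10 of 8 (oxidative addition and reductive elimination at copper, or carbocupration and loss of bromide), which forms C10–C11. The closest known reaction type is the copper-mediated coupling of (E)-alkenyldialkylboranes with 1-bromoalkynes to conjugated (E)-enynes, a union of two carbons that are both nucleophilic in their normal form, made possible by the polarity reversal at C10. No ring is closed and no stereocentre is formed: C5 and C8 are remote and untouched, and the alkene geometry follows from syn addition of B–H and retention in the transfer from boron to copper to carbon. The step needs hydroboration of the terminal alkyne only, which the terminal position of C11≡C12 against the 1,2-disubstituted, bromine-bearing diene and the steric demand of Cy2BH should secure. It also needs reaction at the C(sp)–Br bond of 8 and not at the C(sp2)–Br bond at C20, which the far higher electrophilicity of the bromoalkyne toward organocopper and the absence of palladium should secure. The methyl ester is matched to methoxide, so exchange at C1 is degenerate.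

**Compound list**
1 | (S)-2-(but-3-en-1-yl)oxirane | C=CCC[C@H]1CO1 | starting material
2 | (S)-octa-1,7-dien-4-ol | C=CC[C@@H](O)CCC=C | intermediate
3 | [(2S,5S)-5-(prop-2-en-1-yl)oxolan-2-yl]methanol | C=CC[C@@H]1CC[C@@H](CO)O1 | intermediate
4 | methyl (2E)-4-[(2S,5S)-5-(hydroxymethyl)oxolan-2-yl]but-2-enoate | COC(=O)/C=C/C[C@@H]1CC[C@@H](CO)O1 | intermediate
5 | methyl 4-[(2R,5S)-5-(hydroxymethyl)oxolan-2-yl]butanoate | COC(=O)CCC[C@@H]1CC[C@@H](CO)O1 | intermediate
6 | methyl 4-[(2R,5S)-5-formyloxolan-2-yl]butanoate | COC(=O)CCC[C@@H]1CC[C@@H](C=O)O1 | intermediate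
7 | methyl 4-[(2R,5S)-5-ethynyloxolan-2-yl]butanoate | COC(=O)CCC[C@@H]1CC[C@@H](C#C)O1 | intermediate
8 | methyl 4-[(2R,5S)-5-(bromoethynyl)oxolan-2-yl]butanoate | COC(=O)CCC[C@@H]1CC[C@@H](C#CBr)O1 | intermediate
9 | hept-6-yn-1-ol | C#CCCCCCO | starting material
10 | hept-6-ynal | C#CCCCCC=O | intermediate
11 | (2E)-non-2-en-8-ynal | C#CCCCC/C=C/C=O | intermediate
12 | (1Z,3E)-1-bromodeca-1,3-dien-9-yne | C#CCCCC/C=C/C=C\Br | intermediate
13 | [(1E,7E,9Z)-10-bromodeca-1,7,9-trien-1-yl]dicyclohexylborane | Br/C=C\C=C\CCCC/C=C/B(C1CCCCC1)C1CCCCC1 | intermediate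
14 | sodium [(1E,7E,9Z)-10-bromodeca-1,7,9-trien-1-yl]dicyclohexyl(methoxy)borate | [Na+].CO[B-](/C=C/CCCC/C=C/C=C\Br)(C1CCCCC1)C1CCCCC1 | intermediate
15 | methyl 4-[(2R,5S)-5-[(3E,9E,11Z)-12-bromododeca-3,9,11-trien-1-yn-1-yl]oxolan-2-yl]butanoate | COC(=O)CCC[C@@H]1CC[C@@H](C#C/C=C/CCCC/C=C/C=C\Br)O1 | target

**Count**
Total step count: 11. Longest linear sequence: 8 steps (steps 1–7, then step 11); the second branch is steps 8–10.

**Steps most likely to fail, with fallbacks**

1. Step 11. The hydroboration may not stay on the terminal alkyne and may attack the bromodiene, the alkenylcopper may dimerise, or methoxide may eliminate HBr from the (Z)-bromoalkene before the coupling is complete. The fallback returns to normal polarity with a Sonogashira coupling; it sets out from 12 and from 7 (taken before step 7) and comes back to the route at 15. Hydrozirconation of 12 with Cp2Zr(H)Cl (THF, rt) should give chlorido[(1E,7E,9Z)-10-bromodeca-1,7,9-trien-1-yl]bis(cyclopentadienyl)zirconium F1 (not isolated; the cyclopentadienyl rings are written sigma-bound in its SMILES). I2 at 0 °C should cleave F1 with retention to (1E,7E,9Z)-10-bromo-1-iododeca-1,7,9-triene F2. F2 and 7 are then coupled with Pd(PPh3)4 (zerovalent palladium, 3 mol %), CuI (5 mol %) and iPr2NH in THF at 0 °C. Oxidative addition into the carbon–iodine bond is expected to outrun that into the C20–Br bond, so 15 should result.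

2. Step 10. The kinetic preference for the Z bromoalkene may be incomplete, and the Z isomer may lose HBr to excess base. The fallback installs C20 as a 1,1-dibromoalkene and removes one bromine by palladium-catalysed hydrogenolysis. Because Bu3SnH and palladium would also hydrostannylate a terminal alkyne, the alkyne is silylated first. It sets out from 9 and comes back at 12. Treatment of 9 with n-BuLi (2.1 equiv) and Me3SiCl (2.2 equiv) in THF (–78 °C → rt) should give trimethyl{[7-(trimethylsilyl)hept-6-yn-1-yl]oxy}silane F3 (not isolated), whose O–Si bond is cleaved by dilute aqueous HCl in the work-up to give 7-(trimethylsilyl)hept-6-yn-1-ol F4. Oxidation under the conditions of step 8 should give 7-(trimethylsilyl)hept-6-ynal F5, and the Wittig reaction of step 9 should give (2E)-9-(trimethylsilyl)non-2-en-8-ynal F6. Ramirez olefination (CBr4, PPh3, CH2Cl2, 0 °C) should then give [(7E)-10,10-dibromodeca-7,9-dien-1-yn-1-yl]trimethylsilane F7. Pd(PPh3)4 (zerovalent palladium, 4 mol %) with Bu3SnH (1.05 equiv) in toluene at rt should replace only the bromine trans to the dienyl chain, where oxidative addition is less hindered, leaving [(7E,9Z)-10-bromodeca-7,9-dien-1-yn-1-yl]trimethylsilane F8. K2CO3 in MeOH at rt then removes the silyl group and should give 12.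

3. Step 6. The alpha-oxygenated aldehyde may enolise in basic methanol before it is homologated, which would erode the trans relationship at C8. The fallback makes the alkyne carbon without base acting on the aldehyde and arrives directly at the bromoalkyne level; it sets out from 6 and comes back at 8, so step 7 is then not needed. Ramirez olefination of 6 (CBr4, PPh3, CH2Cl2, 0 °C) should give methyl 4-[(2R,5S)-5-(2,2-dibromoethenyl)oxolan-2-yl]butanoate F9. Dehydrobromination of F9 with DBU in DMSO at rt should give 8.

**Further compounds**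
F1 | step 11 | chlorido[(1E,7E,9Z)-10-bromodeca-1,7,9-trien-1-yl]bis(cyclopentadienyl)zirconium | Cl[Zr](/C=C/CCCC/C=C/C=C\Br)(C1C=CC=C1)C1C=CC=C1
F2 | step 11 | (1E,7E,9Z)-10-bromo-1-iododeca-1,7,9-triene | I/C=C/CCCC/C=C/C=C\Br
F3 | step 10 | trimethyl{[7-(trimethylsilyl)hept-6-yn-1-yl]oxy}silane | C[Si](C)(C)C#CCCCCCO[Si](C)(C)C
F4 | step 10 | 7-(trimethylsilyl)hept-6-yn-1-ol | C[Si](C)(C)C#CCCCCCO
F5 | step 10 | 7-(trimethylsilyl)hept-6-ynal | C[Si](C)(C)C#CCCCCC=O
F6 | step 10 | (2E)-9-(trimethylsilyl)non-2-en-8-ynal | C[Si](C)(C)C#CCCCC/C=C/C=O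
F7 | step 10 | [(7E)-10,10-dibromodeca-7,9-dien-1-yn-1-yl]trimethylsilane | C[Si](C)(C)C#CCCCC/C=C/C=C(Br)Br
F8 | step 10 | [(7E,9Z)-10-bromodeca-7,9-dien-1-yn-1-yl]trimethylsilane | C[Si](C)(C)C#CCCCC/C=C/C=C\Br
F9 | step 6 | methyl 4-[(2R,5S)-5-(2,2-dibromoethenyl)oxolan-2-yl]butanoate | COC(=O)CCC[C@@H]1CC[C@@H](C=C(Br)Br)O1
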